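If you must pick the charge for the next run within the hour, ask one question: does more solid substrate buy more ring by 12 min? Maple, ash and elm differ in charge.

| flask | solid substrate | remark | time |
|---|---|---|---|
| south | 22 mM | run made earlier |  |
| maple | 20 mM |  | 12 min |
| ash | 40 mM |  | 12 min |
| elm | 80 mM |  | 12 min |

south run (percent of the solid substrate charged)

| time / min | ring / % | solid substrate / % |
|---|---|---|
| 0.333 | 0.6 | 96.9 |
| 0.500 | 1.7 | 95.3 |
| 1.00 | 1.3 | 87.5 |
| 1.50 | 4.6 | 83.9 |
| 2.50 | 7.4 | 78.6 |
| 4.00 | 15.2 | 69.3 |

(standard deviation of a reading: 1 percentage point)

- the analysis behind the earlier runs scatters by 1 percentage point, standard deviation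
- at the start none of the solid substrate is in solution
- a reading or a percentage of ring counts all its forms, free or not
- the concentration of ring that is asked is that of its free form alone
- "hardly changes" means that all values lie within two and a half points (for a concentration: within two and a half percent of the largest)

* [ring] (only what is free in solution) at the end for maple, ash, elm, in this order
* the shape of the row from first to last (falls all the way / hardly changes / rises, then falls / rises all the way / falls, then rises)

Start with the last two south readings, which scatter by 1 percentage point. Ring climbs from 7.4 % at 2.50 min to 15.2 % at 4.00 min. Call the ring pace the concentration of ring gained per minute while solid substrate stands in the flask; south's readings give 1.14 mM min⁻¹. Over the same interval the solid loses 1.36 mM min⁻¹.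

What has left the solid but isn't yet ring is 14.0 % and then 15.5 %. That change lies within the scatter, so I take the solution as level and both paces as independent of the charge. One run can't prove this.

Maple has the smallest charge. At that loss it should last 14.7 min, longer than the run. My reckoning therefore continues south's last reading at the ring pace, which gives 12.5 mM in each flask, provided ring stays free. Charge 20 mM, since ash and elm should add solid and no ring.

The forecast gives 12.5 mM, 12.5 mM and 12.5 mM, so hardly changes: “While solid remains, the solution stays at this level whatever the charge”. My figure is the same.

The flasks give 11.5 mM, 11.5 mM and 11.5 mM, so hardly changes.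

    starting material → ring (k = 0.00575 s⁻¹)
    2 starting material → open dimer (k = 0.144 L mol⁻¹ s⁻¹)
    crystals ⇌ ring, rate k3*(cs3 - [ring]) while solid is left; crystals form when [ring] > cs3 (solubility = 18.0 mM, k = 0.541 s⁻¹)
    solid substrate ⇌ starting material, rate k4*(cs4 - [starting material]) while solid is left; crystals form when [starting material] > cs4 (solubility = 4.60 mM, k = 0.0123 s⁻¹)

From 6.00 min to 12.0 min, the ring pace is 1.03 mM min⁻¹ in maple and 1.03 mM min⁻¹ in elm, where south's scattered readings gave 1.14 mM min⁻¹. At 5.20 min in maple, each step taken net, starting material is made 1.01 times as fast as it is used up, a steady state, and at 12.0 min it stands at 15.0 % of maple's charge, with 19.3 % of that charge still solid substrate.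

The earlier runs and the new flask are simulated with made-up constants, and the scatter is random.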